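**Strategy.** The cycloheptane ring is cut into a three-carbon unit (C4–C5–C6 of the cyclohepta[b]furanone: CH2, carbinol, CHMe) and a four-carbon unit (C3a–C8a–C8–C7). A diethylzinc-mediated (4+3) cycloaddition of the methyl-oxyallyl cation from 1,3-dibromobutan-2-one with an enantiopure 2-furyl carbinol forms C3a–C4 and C6–C7 in one operation. It exploits two features: the C5 oxygen flanked by C4 and C6 (an oxyallyl cation) and the C7 tertiary hydroxyl, which is the furan oxygen. The side-chain carbinol, the later enone carbonyl, directs face and C6 configuration through a zinc chelate and is erased at the end. The oxygen bridge is then opened and the lactone closed by tandem Michael addition/olefination.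

Key step: step 4

Numbering: ring atoms carry the locants of the target cyclohepta[b]furan-2-one throughout (C3a, C4, C5, C6, C7, C8, C8a); in the 8-oxabicyclo[3.2.1]octane names of the compound list these are C5, C4, C3, C2, C1, C7 and C6.

Assumption: the facial sense of the zinc chelate model in step 4 makes the (R)-carbinol the required antipode; this centre is oxidized away in step 15, so the (S)-carbinol from the (R)-catalyst would serve equally if the sense were the reverse.

Step 1
Reactants: 1 N-methoxy-N-methylfuran-2-carboxamide; 2 prop-1-yn-1-ylmagnesium bromide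
Product: 3 1-(furan-2-yl)but-2-yn-1-one
Conditions: THF, −78 to 0 °C; aq NH4Cl
Reagents that add atoms: none
Why: Weinreb ketone synthesis, in which the magnesium chelate of the tetrahedral adduct survives until work-up and so prevents a second addition.

Step 2
Reactants: 3 1-(furan-2-yl)but-2-yn-1-one
Product: 4 (R)-1-(furan-2-yl)but-2-yn-1-ol
Conditions: (S)-Me-CBS [(S)-1-methyl-3,3-diphenyltetrahydro-1H,3H-pyrrolo[1,2-c][1,3,2]oxazaborole] (20 mol %), BH3·SMe2, THF, −30 °C; MeOH
Reagents that add atoms: none
Why: Corey–Bakshi–Shibata reduction, in which the slim propynyl group takes the place of the small substituent and the furyl that of the large one, so that the (S)-catalyst should deliver hydride to give the (R)-carbinol.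

Step 3
Reactants: 4 (R)-1-(furan-2-yl)but-2-yn-1-ol
Product: 5 (R,E)-1-(furan-2-yl)but-2-en-1-ol
Conditions: NaAlH2(OCH2CH2OMe)2, THF, 0 °C to rt; aq potassium sodium tartrate
Reagents that add atoms: none
Why: hydroxyl-directed trans-hydroalumination of the propargylic alcohol followed by protonolysis should give the E-alkene only and leaves the carbinol centre untouched.

Step 4
Reactants: 5 (R,E)-1-(furan-2-yl)but-2-en-1-ol; 6 1,3-dibromobutan-2-one
Product: 9 (1R,2R,5R)-1-[(1R,2E)-1-hydroxybut-2-en-1-yl]-2-methyl-8-oxabicyclo[3.2.1]oct-6-en-3-one, via ethylzinc alkoxide 7 (not isolated), via zinc oxyallyl cation 8 (not isolated)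
Conditions: Et2Zn (2.5 equiv), PhMe, 0 °C; then 6 (1.5 equiv) added slowly, 0 °C to rt; aq NH4Cl
Reagents that add atoms: none
Why: Et2Zn first makes the ethylzinc alkoxide 7 and then, by bromine–zinc exchange and loss of bromide from 6, the zinc-bound 1-methyl-2-oxyallyl cation 8, which adds across the furan 2,5-positions in a (4+3) cycloaddition, the reaction type established for diethylzinc-generated oxyallyl cations and secondary 2-furyl carbinols. The seven-membered ring is closed intermolecularly in a concerted but asynchronous way: the unsubstituted oxyallyl terminus (C4) should bond first to the unsubstituted, most nucleophilic furan carbon (C3a), and the methyl-bearing terminus (C6) then closes onto the substituted carbon (C7); the furan oxygen becomes the C7–O–C3a bridge and no other ring is formed. C3a and C7 are set together by suprafacial addition to the furan, and their absolute sense by the carbinol centre: in the zinc chelate (alkoxide zinc bound to the oxyallyl oxygen, carbinol hydrogen eclipsing furan C3–H) the cation is delivered to the furan face that carries the alkoxide oxygen. The same chelate enforces the extended transition state, which places the methyl of the W-shaped (Z) cation at C6 on the side of the oxygen bridge (axial), as the target requires. The step needs head-to-head orientation and face selectivity; the first rests on the electronic bias just described, the second on the chelate.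

Step 5
Reactants: 9 (1R,2R,5R)-1-[(1R,2E)-1-hydroxybut-2-en-1-yl]-2-methyl-8-oxabicyclo[3.2.1]oct-6-en-3-one
Product: 10 tert-butyldimethylsilyl ether of 9 at the side-chain hydroxyl
Conditions: TBSOTf, 2,6-lutidine, CH2Cl2, −78 °C
Reagents that add atoms: tert-butyldimethylsilyl triflate, CC(C)(C)[Si](C)(C)OS(=O)(=O)C(F)(F)F
Why: O-silylation of the hindered secondary alcohol by the silyl triflate is far faster than enol silylation of the ketone with the weak base 2,6-lutidine, and no stereocentre is touched.

Step 6
Reactants: 10 tert-butyldimethylsilyl ether of 9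
Product: 11 exo,exo-diol of 10 (hydroxyls at C8a and C8 both on the face of the oxygen bridge)
Conditions: K2OsO4·2H2O (2 mol %), N-methylmorpholine N-oxide, acetone/H2O, 0 °C
Reagents that add atoms: N-methylmorpholine N-oxide, C[N+]1([O-])CCOCC1; water, O
Why: Upjohn dihydroxylation, in which the strained ring alkene should react well before the side-chain E-alkene screened by its silyloxy-bearing neighbour, and osmium tetroxide adds from the exo face (the face of the oxygen bridge), which sets the C8a–O bond of the future lactone.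

Step 7
Reactants: 11 exo,exo-diol; 12 2-(diethoxyphosphoryl)acetic acid
Product: 13 C8a mono[2-(diethoxyphosphoryl)acetate] of 11
Conditions: DCC, 4-(dimethylamino)pyridine (cat.), CH2Cl2, 0 °C
Reagents that add atoms: none
Why: Steglich esterification, in which the C8a hydroxyl next to the CH bridgehead C3a should be acylated in preference to the C8 hydroxyl flanked by the quaternary C7 and its silyloxy side chain.

Step 8
Reactants: 13 C8a mono(phosphonoacetate)
Product: 14 C8 ketone of 13
Conditions: Dess–Martin periodinane, NaHCO3, CH2Cl2, 0 °C to rt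
Reagents that add atoms: none
Why: buffered Dess–Martin oxidation of the remaining secondary alcohol gives the C8 ketone under neutral conditions that do not enolize it toward the acyloxy-bearing C8a.

Step 9
Reactants: 14 C8 ketone
Product: 15 C8 endo alcohol (trans to the C8a ester)
Conditions: NaBH4, MeOH/CH2Cl2, −78 °C
Reagents that add atoms: none
Why: the strained C8 ketone, activated by two α-oxygens, should be reduced before the C5 ketone (screened by the axial C6 methyl on one face and by the two-carbon bridge on the other), and hydride enters from the open exo face to give the endo alcohol, which is the C8 configuration of the target.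

Step 10
Reactants: 15 C8 endo alcohol; 16 angelic acid
Product: 18 C8 angelate of 15, via mixed anhydride 17 (not isolated)
Conditions: 16, 2,4,6-trichlorobenzoyl chloride, Et3N, PhMe, rt; then 15, 80 °C
Reagents that add atoms: none
Why: Yamaguchi-type acylation through the mixed anhydride, run without a nucleophilic amine catalyst, is the established way to acylate hindered secondary alcohols with angelic acid while keeping the Z double bond.

Step 11
Reactants: 18 C8 angelate
Product: 19 ring-opened cyclohept-2-enone with the C7 oxygen as triethylsilyl ether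
Conditions: TESOTf, Et3N, CH2Cl2, −78 to 0 °C
Reagents that add atoms: triethylsilyl triflate, CC[Si](CC)(CC)OS(=O)(=O)C(F)(F)F
Why: silyl-triflate-mediated β-elimination of a β-alkoxy ketone, in which enol silylation toward C4 (the only α-carbon with an axial hydrogen) expels the bridge oxygen from C3a to give the C3a=C4 enone while the released tertiary C7 oxygen is trapped as its silyl ether.

Step 12
Reactants: 19 ring-opened cyclohept-2-enone
Product: 21 silyl-protected α-methylene lactone, via phosphonate lactone 20 (not isolated)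
Conditions: KOtBu (1.1 equiv), THF, 0 °C; then (CH2O)n, 0 °C to rt
Reagents that add atoms: formaldehyde (from paraformaldehyde), C=O
Why: tandem intramolecular Michael addition/Horner–Wadsworth–Emmons olefination, in which the ester tether delivers the phosphonate carbanion to C3a on the face of the C8a–O bond (5-exo-trig), fixing the cis ring fusion, and the resulting phosphonate anion then olefinates formaldehyde.

Step 13
Reactants: 21 silyl-protected α-methylene lactone
Product: 22 C7 hydroxy C5 ketone with free side-chain carbinol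
Conditions: HF·pyridine, THF/pyridine, 0 °C to rt
Reagents that add atoms: none
Why: fluoride cleaves both silyl ethers under buffered acidic conditions that spare the angelate, the α-methylene lactone and the base-sensitive β-hydroxy ketone.

Step 14
Reactants: 22 C7 hydroxy C5 ketone
Product: 23 C5,C7-diol with side-chain allylic alcohol
Conditions: Me4NBH(OAc)3, AcOH/MeCN, −30 °C
Reagents that add atoms: none
Why: Evans–Saksena reduction, in which the tertiary C7 hydroxyl binds boron and delivers hydride internally to the β-ketone on its own ring face, giving the 1,3-anti diol (C5 carbinol of the target) while the esters and the enoate are inert.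

Step 15
Reactants: 23 C5,C7-diol with side-chain allylic alcohol
Product: 24 target (CNP0149130.1)
Conditions: MnO2, CH2Cl2, rt
Reagents that add atoms: none
Why: MnO2 oxidizes only the allylic secondary alcohol, giving the E-enone and leaving the saturated secondary and the tertiary alcohols.

**Compound list**

1 | N-methoxy-N-methylfuran-2-carboxamide | CON(C)C(=O)c1ccco1 | starting material
2 | prop-1-yn-1-ylmagnesium bromide | CC#C[Mg]Br | starting material
3 | 1-(furan-2-yl)but-2-yn-1-one | CC#CC(=O)c1ccco1 | intermediate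
4 | (R)-1-(furan-2-yl)but-2-yn-1-ol | CC#C[C@@H](O)c1ccco1 | intermediate
5 | (R,E)-1-(furan-2-yl)but-2-en-1-ol | C/C=C/[C@@H](O)c1ccco1 | intermediate
6 | 1,3-dibromobutan-2-one | CC(Br)C(=O)CBr | starting material
7 | ethylzinc alkoxide of 5 | C/C=C/[C@@H](O[Zn]CC)c1ccco1 | intermediate
8 | ethylzinc-bound 1-methyl-2-oxyallyl cation, bromide | C[CH+]C(=C)O[Zn]CC.[Br-] | intermediate
9 | (1R,2R,5R)-1-[(1R,2E)-1-hydroxybut-2-en-1-yl]-2-methyl-8-oxabicyclo[3.2.1]oct-6-en-3-one; methyl axial, on the face of the oxygen bridge | C1[C@H]2CC(=O)[C@H](C)[C@@](O2)([C@H](O)/C=C/C)C=1 | intermediate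
10 | (1R,2R,5R)-1-[(1R,2E)-1-(tert-butyldimethylsilyloxy)but-2-en-1-yl]-2-methyl-8-oxabicyclo[3.2.1]oct-6-en-3-one | C1[C@H]2CC(=O)[C@H](C)[C@@](O2)([C@H](O[Si](C)(C)C(C)(C)C)/C=C/C)C=1 | intermediate
11 | 6-exo,7-exo-dihydroxy derivative of 10 (8-oxabicyclo[3.2.1]octan-3-one; both hydroxyls syn to the oxygen bridge; C1, C2, C5 as in 9) | O[C@@H]1[C@H]2CC(=O)[C@H](C)[C@@](O2)([C@H](O[Si](C)(C)C(C)(C)C)/C=C/C)[C@@H]1O | intermediate
12 | 2-(diethoxyphosphoryl)acetic acid | CCOP(=O)(OCC)CC(=O)O | starting material
13 | 6-exo-[2-(diethoxyphosphoryl)acetoxy]-7-exo-hydroxy derivative (mono-ester of 11 at bicyclic C6) | CCOP(=O)(OCC)CC(=O)O[C@@H]1[C@H]2CC(=O)[C@H](C)[C@@](O2)([C@H](O[Si](C)(C)C(C)(C)C)/C=C/C)[C@@H]1O | intermediate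
14 | 6-exo-[2-(diethoxyphosphoryl)acetoxy]-8-oxabicyclo[3.2.1]octane-3,7-dione derivative (7-ketone of 13) | CCOP(=O)(OCC)CC(=O)O[C@@H]1[C@H]2CC(=O)[C@H](C)[C@@](O2)([C@H](O[Si](C)(C)C(C)(C)C)/C=C/C)C1=O | intermediate
15 | 6-exo-[2-(diethoxyphosphoryl)acetoxy]-7-endo-hydroxy derivative (trans; 7-hydroxyl anti to the oxygen bridge) | CCOP(=O)(OCC)CC(=O)O[C@@H]1[C@H]2CC(=O)[C@H](C)[C@@](O2)([C@H](O[Si](C)(C)C(C)(C)C)/C=C/C)[C@H]1O | intermediate
16 | angelic acid, (Z)-2-methylbut-2-enoic acid | C/C=C(/C)C(=O)O | starting material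
17 | (Z)-2-methylbut-2-enoic 2,4,6-trichlorobenzoic anhydride | C/C=C(/C)C(=O)OC(=O)c1c(Cl)cc(Cl)cc1Cl | intermediate
18 | 7-endo (Z)-2-methylbut-2-enoate of 15 | CCOP(=O)(OCC)CC(=O)O[C@@H]1[C@H]2CC(=O)[C@H](C)[C@@](O2)([C@H](O[Si](C)(C)C(C)(C)C)/C=C/C)[C@H]1OC(=O)/C(C)=C\C | intermediate
19 | 6-[(1R,2E)-1-(tert-butyldimethylsilyloxy)but-2-en-1-yl]-4-[2-(diethoxyphosphoryl)acetoxy]-7-methyl-5-[(Z)-2-methylbut-2-enoyloxy]-6-(triethylsilyloxy)cyclohept-2-en-1-one; 4-acyloxy, 6-silyloxy and 7-methyl on one ring face, 5-angeloyloxy and the side chain on the other | CCOP(=O)(OCC)CC(=O)O[C@@H]1C=CC(=O)[C@H](C)[C@@](O[Si](CC)(CC)CC)([C@H](O[Si](C)(C)C(C)(C)C)/C=C/C)[C@H]1OC(=O)/C(C)=C\C | intermediate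
20 | 3-(diethoxyphosphoryl) cis-fused lactone (3-phosphono analogue of 21; C3 unassigned) | CCOP(=O)(OCC)C1C(=O)O[C@@H]2[C@H]1CC(=O)[C@H](C)[C@@](O[Si](CC)(CC)CC)([C@H](O[Si](C)(C)C(C)(C)C)/C=C/C)[C@H]2OC(=O)/C(C)=C\C | intermediate
21 | 7-[(1R,2E)-1-(tert-butyldimethylsilyloxy)but-2-en-1-yl]-6-methyl-3-methylidene-2,5-dioxo-7-(triethylsilyloxy)octahydro-2H-cyclohepta[b]furan-8-yl (Z)-2-methylbut-2-enoate; ring configuration as in 24 | C=C1C(=O)O[C@@H]2[C@H]1CC(=O)[C@H](C)[C@@](O[Si](CC)(CC)CC)([C@H](O[Si](C)(C)C(C)(C)C)/C=C/C)[C@H]2OC(=O)/C(C)=C\C | intermediate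
22 | 7-hydroxy-7-[(1R,2E)-1-hydroxybut-2-en-1-yl]-6-methyl-3-methylidene-2,5-dioxooctahydro-2H-cyclohepta[b]furan-8-yl (Z)-2-methylbut-2-enoate; ring configuration as in 24 | C=C1C(=O)O[C@@H]2[C@H]1CC(=O)[C@H](C)[C@@](O)([C@H](O)/C=C/C)[C@H]2OC(=O)/C(C)=C\C | intermediate
23 | 5,7-dihydroxy-7-[(1R,2E)-1-hydroxybut-2-en-1-yl]-6-methyl-3-methylidene-2-oxooctahydro-2H-cyclohepta[b]furan-8-yl (Z)-2-methylbut-2-enoate; ring configuration as in 24 | C=C1C(=O)O[C@@H]2[C@H]1C[C@@H](O)[C@H](C)[C@@](O)([C@H](O)/C=C/C)[C@H]2OC(=O)/C(C)=C\C | intermediate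
24 | (3aS,5R,6S,7S,8S,8aR)-7-[(E)-but-2-enoyl]-5,7-dihydroxy-6-methyl-3-methylidene-2-oxooctahydro-2H-cyclohepta[b]furan-8-yl (Z)-2-methylbut-2-enoate | C=C1C(=O)O[C@@H]2[C@H]1C[C@@H](O)[C@H](C)[C@@](O)(C(=O)/C=C/C)[C@H]2OC(=O)/C(C)=C\C | target

**Step count and risks**

Total: 15 steps. Longest linear sequence: 15 steps (1 to 24).

Step 4 (key step). What may go wrong: the methyl-bearing terminus of 8 bonds to C3a instead of C7, the zinc chelate gives poor face selectivity, or the allylic furyl carbinol ionizes under the zinc halide that forms. Fallback, setting out from 5 and coming back at 10: the same two bonds are made by a rhodium-carbenoid tandem cyclopropanation/Cope rearrangement, whose orientation is fixed by mechanism. 5 is silylated (TBSCl, imidazole, DMF) to the silyl ether F1. F1 and methyl 3-(tert-butyldimethylsilyloxy)-2-diazobut-3-enoate F2 (from methyl acetoacetate by diazo transfer and enol silylation) are combined with Rh2(PTAD)4 (hexanes, −30 °C to rt; the catalyst enantiomer that, matched with the carbinol, delivers the drawn configuration) to give the oxabicyclooctadiene F3, the carbenoid carbon bonding to the unsubstituted furan carbon. Et3N·3HF (THF, 0 °C) cleaves only the silyl enol ether to give the β-keto ester F4. Its dianion (NaH, then nBuLi, THF, −78 °C) is methylated by MeI at the γ-carbon (future C6) from the exo face to give F5, and Krapcho demethoxycarbonylation (LiCl, wet DMSO, 120 °C) returns 10.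

Step 12. What may go wrong: the potassium phosphonate or residual alkoxide eliminates the allylic acyloxy group or the β-silyloxy group faster than the 5-exo Michael closure, or epimerizes C6. Fallback, setting out from 18 and coming back at 22: the enone is not preformed. 18 is treated with LiCl and DBU in MeCN, so that reversible retro-oxa-Michael opening of the bridge gives the hydroxy enone F6 only in low stationary concentration, where the soft lithium phosphonate traps it as the phosphonate lactone F7. Paraformaldehyde then gives the hydroxy α-methylene lactone F8, and HF·pyridine removes the remaining silyl ether to give 22.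

Step 10. What may go wrong: acylation of the endo hydroxyl on the concave face next to the quaternary C7 is slow, and forcing it isomerizes the angelate to the tiglate. Fallback, setting out from 15 and coming back at 21: the ester is put on after the bicycle is opened. Excess TESOTf/Et3N converts 15 into the bis(triethylsilyl) enone F9. KOtBu and then paraformaldehyde close the lactone through the phosphonate lactone F10 to the α-methylene lactone F11. Pyridinium p-toluenesulfonate in MeOH at 0 °C frees the secondary C8 hydroxyl to give F12, while the tertiary triethylsilyl and the allylic tert-butyldimethylsilyl ethers stay. The mixed anhydride 17, made as in step 10, then acylates this unencumbered hydroxyl to give 21.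

**Further compounds**

F1 | step 4 | (R,E)-tert-butyl{[1-(furan-2-yl)but-2-en-1-yl]oxy}dimethylsilane | C/C=C/[C@@H](O[Si](C)(C)C(C)(C)C)c1ccco1
F2 | step 4 | methyl 3-(tert-butyldimethylsilyloxy)-2-diazobut-3-enoate | COC(=O)C(=[N+]=[N-])C(=C)O[Si](C)(C)C(C)(C)C
F3 | step 4 | methyl 3-(tert-butyldimethylsilyloxy)-5-[(1R,2E)-1-(tert-butyldimethylsilyloxy)but-2-en-1-yl]-8-oxabicyclo[3.2.1]octa-2,6-diene-2-carboxylate | C1[C@H]2C(C(=O)OC)=C(O[Si](C)(C)C(C)(C)C)C[C@@](O2)([C@H](O[Si](C)(C)C(C)(C)C)/C=C/C)C=1
F4 | step 4 | methyl 5-[(1R,2E)-1-(tert-butyldimethylsilyloxy)but-2-en-1-yl]-3-oxo-8-oxabicyclo[3.2.1]oct-6-ene-2-carboxylate | C1[C@H]2C(C(=O)OC)C(=O)C[C@@](O2)([C@H](O[Si](C)(C)C(C)(C)C)/C=C/C)C=1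
F5 | step 4 | methyl 5-[(1R,2E)-1-(tert-butyldimethylsilyloxy)but-2-en-1-yl]-4-methyl-3-oxo-8-oxabicyclo[3.2.1]oct-6-ene-2-carboxylate, methyl syn to the oxygen bridge | C1[C@H]2C(C(=O)OC)C(=O)[C@H](C)[C@@](O2)([C@H](O[Si](C)(C)C(C)(C)C)/C=C/C)C=1
F6 | step 12 | 6-hydroxy analogue of 19 (tertiary hydroxyl free; ring-opened hydroxy enone, not isolated) | CCOP(=O)(OCC)CC(=O)O[C@@H]1C=CC(=O)[C@H](C)[C@@](O)([C@H](O[Si](C)(C)C(C)(C)C)/C=C/C)[C@H]1OC(=O)/C(C)=C\C
F7 | step 12 | 3-(diethoxyphosphoryl) lactone with free C7 hydroxyl (not isolated) | CCOP(=O)(OCC)C1C(=O)O[C@@H]2[C@H]1CC(=O)[C@H](C)[C@@](O)([C@H](O[Si](C)(C)C(C)(C)C)/C=C/C)[C@H]2OC(=O)/C(C)=C\C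
F8 | step 12 | C7 hydroxy analogue of 21 (side chain still tert-butyldimethylsilyl ether) | C=C1C(=O)O[C@@H]2[C@H]1CC(=O)[C@H](C)[C@@](O)([C@H](O[Si](C)(C)C(C)(C)C)/C=C/C)[C@H]2OC(=O)/C(C)=C\C
F9 | step 10 | analogue of 19 with a triethylsilyl ether in place of the angelate | CCOP(=O)(OCC)CC(=O)O[C@@H]1C=CC(=O)[C@H](C)[C@@](O[Si](CC)(CC)CC)([C@H](O[Si](C)(C)C(C)(C)C)/C=C/C)[C@H]1O[Si](CC)(CC)CC
F10 | step 10 | 3-(diethoxyphosphoryl) lactone with C8 triethylsilyl ether (not isolated) | CCOP(=O)(OCC)C1C(=O)O[C@@H]2[C@H]1CC(=O)[C@H](C)[C@@](O[Si](CC)(CC)CC)([C@H](O[Si](C)(C)C(C)(C)C)/C=C/C)[C@H]2O[Si](CC)(CC)CC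
F11 | step 10 | analogue of 21 with a triethylsilyl ether at C8 in place of the angelate | C=C1C(=O)O[C@@H]2[C@H]1CC(=O)[C@H](C)[C@@](O[Si](CC)(CC)CC)([C@H](O[Si](C)(C)C(C)(C)C)/C=C/C)[C@H]2O[Si](CC)(CC)CC
F12 | step 10 | C8 alcohol corresponding to 21 (angelate absent) | C=C1C(=O)O[C@@H]2[C@H]1CC(=O)[C@H](C)[C@@](O[Si](CC)(CC)CC)([C@H](O[Si](C)(C)C(C)(C)C)/C=C/C)[C@H]2O
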